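Everything rests on cutting the side chain at C2'–C3'. C2' is a secondary carbinol carbon whose two neighbours, C1'H2 (bound to C2 of the pyranone ring) and C3'H2, are sterically almost alike, so reduction of a C2' ketone could hardly tell them apart. A nickel-hydride three-component coupling instead unites a racemic α-bromoalkyl benzoate, methyl pent-4-enoate and a hydrosilane, forming C2'–C3' and the (R)-configured, already O-protected carbinol in one operation under catalyst control. The precursor is racemic 1-bromo-4-(trimethylsilyl)but-3-yn-1-yl benzoate; its silyl-capped alkyne is the latent C2–C3 unit of the pyranone ring, closed later by carbonylative annulation onto 2-iodo-5-methoxyresorcinol, which supplies the benzene ring.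

Key step: step 3

Remark: side-chain locants C1'–C7' run from the pyranone C2 to the ester carbon (C2' is C6 of the ester names); the ligand antipode that gives 6R is assumed to be identified on a model bromide, both antipodes being available.

Step 1
Reactants: 1 4-(trimethylsilyl)but-3-yn-1-ol
Product: 2 4-(trimethylsilyl)but-3-ynal
Conditions: Dess–Martin periodinane (1.2 equiv), CH2Cl2, 0 °C to rt; cold filtration through a short pad (pentane), concentrated cold, used at once
Reagents that add atoms: none
Why: Dess–Martin oxidation of a primary alcohol runs without base, which should keep the β,γ-alkynyl aldehyde from shifting to the conjugated allenal; no stereocenter is formed.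

Step 2
Reactants: 2 4-(trimethylsilyl)but-3-ynal; 3 benzoyl bromide
Product: 4 racemic 1-bromo-4-(trimethylsilyl)but-3-yn-1-yl benzoate
Conditions: ZnBr2 (2 mol %), CH2Cl2, −20 to 0 °C; volatiles removed, used crude
Reagents that add atoms: none
Why: Zinc-bromide-catalysed addition of an acyl bromide across an aldehyde C=O (1-bromoalkyl ester formation) is fast for aliphatic aldehydes at low temperature and should outrun isomerisation of 2; the new centre is racemic and is erased in step 3.

Step 3
Reactants: 4 racemic 1-bromo-4-(trimethylsilyl)but-3-yn-1-yl benzoate; 5 methyl pent-4-enoate (2 equiv)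
Product: 6 methyl (6R)-6-(benzoyloxy)-9-(trimethylsilyl)non-8-ynoate
Conditions: NiBr2·glyme (10 mol %), chiral bis(oxazoline) L* (12 mol %; for example one antipode of 2,2'-(propane-2,2-diyl)bis(4-isopropyl-4,5-dihydrooxazole)), (EtO)3SiH (2 equiv), K3PO4·H2O (2 equiv), Et2O/DMA, rt
Reagents that add atoms: none
Why: Phosphate-activated (EtO)3SiH converts the ligated nickel bromide into a nickel hydride, which adds across the terminal olefin of 5 with the metal at the terminal carbon and gives a primary alkylnickel species carrying the (CH2)4CO2Me chain. Halogen abstraction from either enantiomer of 4 by monovalent nickel gives the same planar α-benzoyloxy radical, so the racemate converges; capture of the radical by the chiral alkylnickel complex and reductive elimination from trivalent nickel form C2'–C3' (C6–C5 of 6), and no ring is closed. The closest known reaction type is the nickel-hydride enantioconvergent coupling of racemic 1-bromoalkyl esters with unactivated terminal olefins and a hydrosilane to esters of dialkyl carbinols; 4 differs only in carrying a silyl-capped internal alkyne. The C2' configuration is set by the chiral ligand on nickel, the benzoate carbonyl serving as the coordinating group that lets the catalyst distinguish the oxygen substituent from the two nearly equal methylene arms. The step needs hydrometalation of the monosubstituted olefin ahead of the alkyne and ahead of plain reduction of the C–Br bond: the alkyne is internal and shielded by the trimethylsilyl group, the olefin is used in excess, and the small silyl cap is kept because it later leaves together with the benzoate.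

Step 4
Reactants: 6 methyl (6R)-6-(benzoyloxy)-9-(trimethylsilyl)non-8-ynoate
Product: 7 methyl (6R)-6-hydroxynon-8-ynoate
Conditions: K2CO3 (1.5 equiv), MeOH, rt
Reagents that add atoms: none
Why: Base-mediated methanolysis (transesterification of the benzoate and protodesilylation of the alkynylsilane) leaves the methyl ester unchanged in methanol and breaks only the acyl–oxygen bond of the benzoate, so C6 stays R.

Step 5
Reactants: 7 methyl (6R)-6-hydroxynon-8-ynoate
Product: 8 methyl (6R)-6-[(tert-butyldimethylsilyl)oxy]non-8-ynoate
Conditions: TBSCl, imidazole, DMF, rt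
Reagents that add atoms: tert-butyldimethylsilyl chloride, CC(C)(C)[Si](C)(C)Cl
Why: Imidazole-promoted silyl ether formation on a secondary alcohol; the ether keeps the homopropargylic hydroxyl away from acylpalladium and alkyne–palladium intermediates in step 7 and, unlike an ester, is a poor leaving group β to the future C1' methylene.

Step 6
Reactants: 9 5-methoxyresorcinol
Product: 10 2-iodo-5-methoxybenzene-1,3-diol
Conditions: I2 (1.0 equiv), NaHCO3, H2O/THF, 0 °C
Reagents that add atoms: iodine, II
Why: Electrophilic aromatic iodination of the resorcinol monoanion in aqueous bicarbonate should go to C2, between the two hydroxyl groups, as it does for resorcinol itself, and one equivalent of iodine at 0 °C limits polyiodination.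

Step 7
Reactants: 8 methyl (6R)-6-[(tert-butyldimethylsilyl)oxy]non-8-ynoate; 10 2-iodo-5-methoxybenzene-1,3-diol (1.3 equiv)
Product: 12 methyl (6R)-6-[(tert-butyldimethylsilyl)oxy]-7-(5-hydroxy-7-methoxy-4-oxo-4H-chromen-2-yl)heptanoate, via aryl alkynyl ketone 11 (not isolated)
Conditions: PdCl2(dppf) (5 mol %), CO (20 bar), Et2NH, 100 °C
Reagents that add atoms: carbon monoxide, [C-]#[O+]
Why: Carbonylative Sonogashira coupling followed by amine-mediated cyclisation (the known palladium route from 2-iodophenols, CO and terminal alkynes to chromones): oxidative addition of 10 to zerovalent palladium, CO insertion and alkynylation give alkynone 11, diethylamine adds to it as a β-aminoenone and one of the two equivalent ortho-phenols displaces the amine, which enforces 6-endo closure to the pyranone ring while the other phenol becomes the chelated 5-OH.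

Step 8
Reactants: 12 methyl (6R)-6-[(tert-butyldimethylsilyl)oxy]-7-(5-hydroxy-7-methoxy-4-oxo-4H-chromen-2-yl)heptanoate
Product: 13 methyl (6R)-6-hydroxy-7-(5-hydroxy-7-methoxy-4-oxo-4H-chromen-2-yl)heptanoate (penithochromone O)
Conditions: HF·pyridine, pyridine/THF, 0 °C to rt
Reagents that add atoms: none
Why: Fluoride cleavage of the silyl ether under buffered, weakly acidic conditions spares the methyl ester and avoids base that could eliminate the C2' oxygen across the acidic C1' methylene; the C2'–O bond is untouched, so the centre stays R.

Compound list
1 | 4-(trimethylsilyl)but-3-yn-1-ol | C[Si](C)(C)C#CCCO | starting material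
2 | 4-(trimethylsilyl)but-3-ynal | C[Si](C)(C)C#CCC=O | intermediate
3 | benzoyl bromide | O=C(Br)c1ccccc1 | starting material
4 | racemic 1-bromo-4-(trimethylsilyl)but-3-yn-1-yl benzoate | C[Si](C)(C)C#CCC(Br)OC(=O)c1ccccc1 | intermediate
5 | methyl pent-4-enoate | COC(=O)CCC=C | starting material
6 | methyl (6R)-6-(benzoyloxy)-9-(trimethylsilyl)non-8-ynoate | COC(=O)CCCC[C@@H](OC(=O)c1ccccc1)CC#C[Si](C)(C)C | intermediate
7 | methyl (6R)-6-hydroxynon-8-ynoate | COC(=O)CCCC[C@@H](O)CC#C | intermediate
8 | methyl (6R)-6-[(tert-butyldimethylsilyl)oxy]non-8-ynoate | COC(=O)CCCC[C@@H](O[Si](C)(C)C(C)(C)C)CC#C | intermediate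
9 | 5-methoxyresorcinol (5-methoxybenzene-1,3-diol) | COc1cc(O)cc(O)c1 | starting material
10 | 2-iodo-5-methoxybenzene-1,3-diol | COc1cc(O)c(I)c(O)c1 | intermediate
11 | methyl (6R)-6-[(tert-butyldimethylsilyl)oxy]-10-(2,6-dihydroxy-4-methoxyphenyl)-10-oxodec-8-ynoate | COC(=O)CCCC[C@@H](O[Si](C)(C)C(C)(C)C)CC#CC(=O)c1c(O)cc(OC)cc1O | intermediate (not isolated)
12 | methyl (6R)-6-[(tert-butyldimethylsilyl)oxy]-7-(5-hydroxy-7-methoxy-4-oxo-4H-chromen-2-yl)heptanoate | COC(=O)CCCC[C@@H](O[Si](C)(C)C(C)(C)C)Cc1cc(=O)c2c(O)cc(OC)cc2o1 | intermediate
13 | methyl (6R)-6-hydroxy-7-(5-hydroxy-7-methoxy-4-oxo-4H-chromen-2-yl)heptanoate (penithochromone O) | COC(=O)CCCC[C@@H](O)Cc1cc(=O)c2c(O)cc(OC)cc2o1 | target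

Total step count: 8. Longest linear sequence: 7 steps (steps 1, 2, 3, 4, 5, 7, 8, from compound 1); step 6 is a one-step side branch.

Steps most likely to fail

Step 3. The nickel hydride may add to the silylalkyne, or the alkyne may tie up low-valent nickel. The bromide may also be reduced or lose HBr towards the enol ester, or the catalyst may discriminate the two faces of the radical poorly. The fallback sets the carbinol by catalytic asymmetric propargylation of an aldehyde; it sets out from 5 and comes back at 7. Linear-selective hydroformylation of 5 (Rh(acac)(CO)2, BiPhePhos, CO/H2, toluene, 80 °C) should give methyl 6-oxohexanoate F1. Addition of allenylboronic acid pinacol ester to F1 under a chiral Brønsted acid (3,3'-bis(2,4,6-triisopropylphenyl)-1,1'-binaphthyl-2,2'-diyl hydrogen phosphate, antipode chosen for R; toluene, 4 Å molecular sieves, −20 °C) should give 7 after aqueous work-up. Steps 1 to 4 are then not needed.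

Step 7. The free ortho-phenols may divert the aroylpalladium species, by CO-free coupling with furan closure or by aryl ester formation. The alkynone may close 5-exo, or lose silanol across C1'–C2' under the hot amine. The fallback separates ketone formation from ring closure on a phenol-masked iodide; it sets out from 10, uses 8, and comes back at 12. Acetylation of 10 (Ac2O, pyridine) gives 2-iodo-5-methoxy-1,3-phenylene diacetate F2. Carbonylative Sonogashira coupling of F2 with 8 at room temperature (PdCl2(PPh3)2, Et3N, CO 1 atm, THF) should stop at methyl (6R)-10-[2,6-bis(acetyloxy)-4-methoxyphenyl]-6-[(tert-butyldimethylsilyl)oxy]-10-oxodec-8-ynoate F3, because no phenoxide is present. Et2NH in MeOH at rt then removes the acetates and closes the pyranone ring through the aminoenone, giving 12.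

Step 6. Iodination may occur at C4 or C6 instead of C2, or run on to polyiodides that are hard to separate from the light-sensitive product. The fallback fixes the position by directed ortho-metalation; it sets out from 9 and comes back at 10. Protection (MOMCl, i-Pr2NEt, CH2Cl2) gives 1-methoxy-3,5-bis(methoxymethoxy)benzene F4. Lithiation between the two acetal oxygens (n-BuLi, THF, 0 °C) and quenching with I2 gives 2-iodo-5-methoxy-1,3-bis(methoxymethoxy)benzene F5. HCl in MeOH then liberates 10.

Further compounds
F1 | step 3 | methyl 6-oxohexanoate | COC(=O)CCCCC=O
F2 | step 7 | 2-iodo-5-methoxy-1,3-phenylene diacetate | COc1cc(OC(C)=O)c(I)c(OC(C)=O)c1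
F3 | step 7 | methyl (6R)-10-[2,6-bis(acetyloxy)-4-methoxyphenyl]-6-[(tert-butyldimethylsilyl)oxy]-10-oxodec-8-ynoate | COC(=O)CCCC[C@@H](O[Si](C)(C)C(C)(C)C)CC#CC(=O)c1c(OC(C)=O)cc(OC)cc1OC(C)=O
F4 | step 6 | 1-methoxy-3,5-bis(methoxymethoxy)benzene | COCOc1cc(OC)cc(OCOC)c1
F5 | step 6 | 2-iodo-5-methoxy-1,3-bis(methoxymethoxy)benzene | COCOc1cc(OC)cc(OCOC)c1I
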